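**Plan**

1. Numbering used throughout: C1 bridgehead CH, C2 CHOH, C3 C(OMe), C4 =CH, C5 allyl bridgehead, C6 CHMe, C7 CHAr, C8 C=O. In the six-membered ring C1–C2–C3–C4–C5–C8 the ketone C8 and the enol ether carbon C3 are 1,4-related through C5–C4. That is the retron of a 2-siloxycyclopropyl ketone (ring C4–C5–C8) opened by retro-aldol.
2. Retrosynthetic cuts, in order: O–CH3 and O–Si; then C4–C5 together with a temporary C4–C8 bond (diazoketone plus silyl enol ether); then C6–CH3, C5–allyl, C1–C2 and C7–aryl on a cyclopentenone.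
3. Forward: the five-membered ring C1–C8–C5–C6–C7 is bought as a 4-silyloxycyclopentenone and decorated. The carbenoid step closes the cyclopropane and the cyclopentanone C1–C2–C3–C4–C8 at once. Fluoride opening of C4–C8 then turns the 5/5/3 tricycle into the bicyclo[3.2.1]octenone.
4. Stereochemistry: C7 from the purchased (R) centre by anti conjugate addition; C1 (trans to aryl) and C2 (anti aldol) from a ring-locked E boron enolate; C6 from cuprate addition anti to aryl; C5 from the tether-enforced face of the cyclopropanation.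

Key step: step 10

Remark: (R)-4-(tert-butyldimethylsilyloxy)cyclopent-2-en-1-one and the aryl Grignard solution are taken as purchasable; locants C1–C8 in the text follow the numbering of the plan for every intermediate.

Step 1
Reactants: 1 (R)-4-(tert-butyldimethylsilyloxy)cyclopent-2-en-1-one; 2 (3,4-dimethoxyphenyl)magnesium bromide
Product: 3 (3S,4R)-4-(tert-butyldimethylsilyloxy)-3-(3,4-dimethoxyphenyl)cyclopentan-1-one
Conditions: 2 (1.3 equiv), CuBr·SMe2 (10 mol %), THF, −78 to −40 °C; aq. NH4Cl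
Reagents that add atoms: none
Why: Copper-catalysed conjugate addition of the aryl Grignard reagent should occur anti to the C4 silyloxy group, the usual facial bias of 4-oxygenated cyclopentenones, so the aryl-bearing carbon (later C7) is set from the purchased stereocentre.

Step 2
Reactants: 3 (3S,4R)-4-(tert-butyldimethylsilyloxy)-3-(3,4-dimethoxyphenyl)cyclopentan-1-one
Product: 4 (R)-4-(3,4-dimethoxyphenyl)cyclopent-2-en-1-one
Conditions: DBU (1.1 equiv), CH2Cl2, −20 to 0 °C, short contact time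
Reagents that add atoms: none
Why: E1cB elimination of the beta-silyloxy group moves the enone to the far side of the ring and leaves the aryl-bearing carbon as the only stereocentre, while low temperature and brief exposure to base should keep the benzylic gamma-hydrogen untouched.

Step 3
Reactants: 4 (R)-4-(3,4-dimethoxyphenyl)cyclopent-2-en-1-one; 5 methacrolein
Product: 7 (4S,5S)-4-(3,4-dimethoxyphenyl)-5-[(1R)-1-hydroxy-2-methylprop-2-en-1-yl]cyclopent-2-en-1-one, via dibutylboron enolate 6 (not isolated)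
Conditions: n-Bu2BOTf, i-Pr2NEt, CH2Cl2, −78 °C; 5, −78 °C; then pH 7 buffer, MeOH, 30% H2O2, 0 °C
Reagents that add atoms: dibutylboron trifluoromethanesulfonate, CCCCB(CCCC)OS(=O)(=O)C(F)(F)F (its Bu2B group stays in 6 only)
Why: Soft enolisation at the alpha-prime carbon gives a ring-locked E(O) boron enolate (kept at −78 °C because it is a 5-substituted cyclopentadiene prone to 1,5-hydrogen shift) whose boron aldol addition through a chair Zimmerman–Traxler transition state should give the anti adduct at C2 and take the aldehyde on the face of C1 opposite to the neighbouring aryl group.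

Step 4
Reactants: 7 (4S,5S)-4-(3,4-dimethoxyphenyl)-5-[(1R)-1-hydroxy-2-methylprop-2-en-1-yl]cyclopent-2-en-1-one
Product: 8 (4S,5S)-5-[(1R)-1-(tert-butyldimethylsilyloxy)-2-methylprop-2-en-1-yl]-4-(3,4-dimethoxyphenyl)cyclopent-2-en-1-one
Conditions: TBSOTf, 2,6-lutidine, CH2Cl2, −78 °C
Reagents that add atoms: tert-butyldimethylsilyl trifluoromethanesulfonate, CC(C)(C)[Si](C)(C)OS(=O)(=O)C(F)(F)F
Why: Silylation of the hindered secondary alcohol with the silyl triflate and a hindered pyridine base is standard and stops retro-aldol cleavage or dehydration of the beta-hydroxy ketone; a silyl group is chosen because an ether with C–H bonds next to oxygen would invite 1,5-insertion in the carbenoid step.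

Step 5
Reactants: 8 (4S,5S)-5-[(1R)-1-(tert-butyldimethylsilyloxy)-2-methylprop-2-en-1-yl]-4-(3,4-dimethoxyphenyl)cyclopent-2-en-1-one
Product: 9 (4S,5S)-5-[(1R)-1-(tert-butyldimethylsilyloxy)-2-oxopropyl]-4-(3,4-dimethoxyphenyl)cyclopent-2-en-1-one
Conditions: O3, CH2Cl2/MeOH, −78 °C, Sudan Red 7B as end-point indicator; then Me2S, −78 °C to rt
Reagents that add atoms: ozone, [O-][O+]=O
Why: Ozonolysis with reductive work-up should cleave the electron-rich 1,1-disubstituted alkene to the methyl ketone well before the electron-poor enone alkene or the veratryl ring reacts, the dye marking the end point.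

Step 6
Reactants: 9 (4S,5S)-5-[(1R)-1-(tert-butyldimethylsilyloxy)-2-oxopropyl]-4-(3,4-dimethoxyphenyl)cyclopent-2-en-1-one
Product: 10 (4R,5S)-5-[(1R)-1-(tert-butyldimethylsilyloxy)-2-oxopropyl]-4-(3,4-dimethoxyphenyl)-2-iodocyclopent-2-en-1-one
Conditions: I2, pyridine, CH2Cl2, 0 °C to rt
Reagents that add atoms: iodine, II
Why: Alpha-iodination of the enone by pyridine addition, iodination and elimination (a Baylis–Hillman-type sequence) is routine for cyclopentenones, and the medium is too weakly basic to expel the beta-silyloxy group or to iodinate the methyl ketone.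

Step 7
Reactants: 10 (4R,5S)-5-[(1R)-1-(tert-butyldimethylsilyloxy)-2-oxopropyl]-4-(3,4-dimethoxyphenyl)-2-iodocyclopent-2-en-1-one; 11 allyltributylstannane
Product: 12 (4S,5S)-5-[(1R)-1-(tert-butyldimethylsilyloxy)-2-oxopropyl]-4-(3,4-dimethoxyphenyl)-2-(prop-2-en-1-yl)cyclopent-2-en-1-one
Conditions: 11 (1.5 equiv), Pd2(dba)3 (5 mol %), AsPh3 (20 mol %), CuI (10 mol %), NMP, rt
Reagents that add atoms: none
Why: Stille coupling of an alpha-iodoenone with an allylstannane under zerovalent palladium with a weakly binding arsine ligand and CuI should proceed at room temperature under neutral conditions, which spares the base-sensitive beta-silyloxy ketone and avoids migration of the allyl double bond.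

Step 8
Reactants: 12 (4S,5S)-5-[(1R)-1-(tert-butyldimethylsilyloxy)-2-oxopropyl]-4-(3,4-dimethoxyphenyl)-2-(prop-2-en-1-yl)cyclopent-2-en-1-one
Product: 14 (1R)-1-(tert-butyldimethylsilyloxy)-1-[(1S,4S,5S)-5-(3,4-dimethoxyphenyl)-4-methyl-3-(prop-2-en-1-yl)-2-(triethylsilyloxy)cyclopent-2-en-1-yl]propan-2-one, via lithium enolate 13 (not isolated)
Conditions: Me2CuLi (from CuI and 2 MeLi), Et2O, −78 °C; then Et3SiCl, Et3N, THF/HMPA, −78 to 0 °C
Reagents that add atoms: lithium dimethylcuprate, [Li+].C[Cu-]C (CH3 to C6; Li stays in 13 only); chlorotriethylsilane, CC[Si](Cl)(CC)CC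
Why: Conjugate addition of the Gilman cuprate should occur anti to the adjacent C7 aryl group and so set C6 (methyl trans to aryl), and O-silylation of the resulting enolate fixes the enol ether regiospecifically between C8 and C5, the saturated methyl ketone being inert to the cuprate at −78 °C.

Step 9
Reactants: 14 (1R)-1-(tert-butyldimethylsilyloxy)-1-[(1S,4S,5S)-5-(3,4-dimethoxyphenyl)-4-methyl-3-(prop-2-en-1-yl)-2-(triethylsilyloxy)cyclopent-2-en-1-yl]propan-2-one
Product: 16 (1R)-1-(tert-butyldimethylsilyloxy)-3-diazo-1-[(1S,4S,5S)-5-(3,4-dimethoxyphenyl)-4-methyl-3-(prop-2-en-1-yl)-2-(triethylsilyloxy)cyclopent-2-en-1-yl]propan-2-one, via trifluoroacetyl ketone 15 (not isolated)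
Conditions: LiN(SiMe3)2, THF, −78 °C; CF3CO2CH2CF3, −78 °C; aq. NH4Cl; then 4-acetamidobenzenesulfonyl azide, Et3N, H2O (1 equiv), MeCN, rt
Reagents that add atoms: 4-acetamidobenzenesulfonyl azide, CC(=O)Nc1ccc(cc1)S(=O)(=O)N=[N+]=[N-]; 2,2,2-trifluoroethyl trifluoroacetate, FC(F)(F)C(=O)OCC(F)(F)F (its CF3CO group stays in 15 only)
Why: Kinetic deprotonation of the methyl group (the only enolisable ketone now that C8 is masked, and on the side away from the silyloxy-bearing C2), trifluoroacetylation and deacylative Regitz diazo transfer should give the terminal diazoketone under conditions that a hindered tetrasubstituted triethylsilyl enol ether tolerates.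

Step 10
Reactants: 16 (1R)-1-(tert-butyldimethylsilyloxy)-3-diazo-1-[(1S,4S,5S)-5-(3,4-dimethoxyphenyl)-4-methyl-3-(prop-2-en-1-yl)-2-(triethylsilyloxy)cyclopent-2-en-1-yl]propan-2-one
Product: 17 (1S,2R,4S,5R,6S,7S,8R)-2-(tert-butyldimethylsilyloxy)-7-(3,4-dimethoxyphenyl)-6-methyl-5-(prop-2-en-1-yl)-8-(triethylsilyloxy)-4,8-cyclobicyclo[3.2.1]octan-3-one (the bicyclo[3.2.1]octane skeleton with an extra C4–C8 bond)
Conditions: Rh2(cap)4 (1 mol %; cap = caprolactamate), CH2Cl2, 40 °C, slow addition of 16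
Reagents that add atoms: none
Why: Loss of N2 at the dirhodium centre gives an electrophilic keto carbenoid at C4 that adds in a concerted, asynchronous [2+1] fashion to the electron-rich tetrasubstituted C8=C5 enol ether; the closest known reaction type is the intramolecular cyclopropanation of a 1-diazohex-5-en-2-one to a bicyclo[3.1.0]hexan-2-one, here applied to a silyl enol ether. The C4–C8 bond closes the cyclopentanone C1–C2–C3–C4–C8 in a 5-exo sense (C5 stays outside that ring) and the C4–C5 bond closes the three-membered ring C4–C5–C8 in the same event. The new stereocentres C4, C5 and C8 are all dictated by C1, because the three-atom tether can reach only the alkene face that carries the C1–C2 bond (cis 5/5 fusion). This places C4 cis to C2, the allyl group on the face opposite to the C6 methyl group, and the C8 oxygen on the allyl face. The step needs chemoselectivity for the enol ether over the allyl alkene, the veratryl ring and 1,5-insertion into the benzylic C7–H bond. The enol ether is the most nucleophilic pi bond and sits at the favoured five-ring distance, the allyl alkene would need an eight-membered ring, and carboxamidate ligands on divalent rhodium give a less electrophilic carbenoid that should prefer cyclopropanation to C–H insertion and aromatic attack.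

Step 11
Reactants: 17 (1S,2R,4S,5R,6S,7S,8R)-2-(tert-butyldimethylsilyloxy)-7-(3,4-dimethoxyphenyl)-6-methyl-5-(prop-2-en-1-yl)-8-(triethylsilyloxy)-4,8-cyclobicyclo[3.2.1]octan-3-one
Product: 19 (1S,2R,5R,6S,7S)-2-(tert-butyldimethylsilyloxy)-7-(3,4-dimethoxyphenyl)-3-methoxy-6-methyl-5-(prop-2-en-1-yl)bicyclo[3.2.1]oct-3-en-8-one, via sulfonium enolate 18 (not isolated)
Conditions: TASF (1.1 equiv), THF/DMPU, −78 °C; then Me2SO4, −78 to 0 °C
Reagents that add atoms: dimethyl sulfate, COS(=O)(=O)OC; tris(dimethylamino)sulfonium difluorotrimethylsilicate, CN(C)[S+](N(C)C)N(C)C.C[Si-](C)(C)(F)F (its cation stays in 18 only)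
Why: Fluoride should remove the triethylsilyl group from the cyclopropanol oxygen faster than the secondary tert-butyldimethylsilyl group, the C8 alkoxide then collapses to the ketone with heterolysis of the C4–C8 bond only (retro-aldol opening of a donor–acceptor cyclopropane, C4 being alpha to the C3 ketone), and the metal-free enolate, whose double bond can only lie between C3 and C4, should be methylated on oxygen by the hard sulfate in a dipolar medium because C4 is neopentyl and hindered.

Step 12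
Reactants: 19 (1S,2R,5R,6S,7S)-2-(tert-butyldimethylsilyloxy)-7-(3,4-dimethoxyphenyl)-3-methoxy-6-methyl-5-(prop-2-en-1-yl)bicyclo[3.2.1]oct-3-en-8-one
Product: 20 (1S,2R,5R,6S,7S)-7-(3,4-dimethoxyphenyl)-2-hydroxy-3-methoxy-6-methyl-5-(prop-2-en-1-yl)bicyclo[3.2.1]oct-3-en-8-one (CNP0232354.1)
Conditions: Bu4NF, THF, 0 °C
Reagents that add atoms: none
Why: Fluoride desilylation under non-acidic conditions spares the methyl enol ether, and the liberated beta-hydroxy ketone cannot undergo retro-aldol cleavage or elimination because the intervening carbon C1 is a bridgehead (Bredt's rule).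

**Compound list**

1 | (R)-4-(tert-butyldimethylsilyloxy)cyclopent-2-en-1-one | O=C1C=C[C@H](O[Si](C)(C)C(C)(C)C)C1 | starting material
2 | (3,4-dimethoxyphenyl)magnesium bromide (THF solution) | COc1ccc([Mg]Br)cc1OC | starting material
3 | (3S,4R)-4-(tert-butyldimethylsilyloxy)-3-(3,4-dimethoxyphenyl)cyclopentan-1-one (aryl and silyloxy trans) | O=C1C[C@@H](c2ccc(OC)c(OC)c2)[C@H](O[Si](C)(C)C(C)(C)C)C1 | intermediate
4 | (R)-4-(3,4-dimethoxyphenyl)cyclopent-2-en-1-one | O=C1C=C[C@H](c2ccc(OC)c(OC)c2)C1 | intermediate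
5 | methacrolein (2-methylprop-2-enal) | CC(=C)C=O | starting material
6 | dibutyl{[(3S)-3-(3,4-dimethoxyphenyl)cyclopenta-1,4-dien-1-yl]oxy}borane (alpha-prime boron enolate of 4) | C1=C[C@H](c2ccc(OC)c(OC)c2)C=C1OB(CCCC)CCCC | intermediate
7 | (4S,5S)-4-(3,4-dimethoxyphenyl)-5-[(1R)-1-hydroxy-2-methylprop-2-en-1-yl]cyclopent-2-en-1-one (4,5-trans, anti aldol) | C1=C[C@H](c2ccc(OC)c(OC)c2)[C@@H]([C@@H](O)C(C)=C)C1=O | intermediate
8 | (4S,5S)-5-[(1R)-1-(tert-butyldimethylsilyloxy)-2-methylprop-2-en-1-yl]-4-(3,4-dimethoxyphenyl)cyclopent-2-en-1-one | C1=C[C@H](c2ccc(OC)c(OC)c2)[C@@H]([C@@H](O[Si](C)(C)C(C)(C)C)C(C)=C)C1=O | intermediate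
9 | (4S,5S)-5-[(1R)-1-(tert-butyldimethylsilyloxy)-2-oxopropyl]-4-(3,4-dimethoxyphenyl)cyclopent-2-en-1-one | C1=C[C@H](c2ccc(OC)c(OC)c2)[C@@H]([C@@H](O[Si](C)(C)C(C)(C)C)C(C)=O)C1=O | intermediate
10 | (4R,5S)-5-[(1R)-1-(tert-butyldimethylsilyloxy)-2-oxopropyl]-4-(3,4-dimethoxyphenyl)-2-iodocyclopent-2-en-1-one | IC1=C[C@H](c2ccc(OC)c(OC)c2)[C@@H]([C@@H](O[Si](C)(C)C(C)(C)C)C(C)=O)C1=O | intermediate
11 | allyltributylstannane | C=CC[Sn](CCCC)(CCCC)CCCC | starting material
12 | (4S,5S)-5-[(1R)-1-(tert-butyldimethylsilyloxy)-2-oxopropyl]-4-(3,4-dimethoxyphenyl)-2-(prop-2-en-1-yl)cyclopent-2-en-1-one | C=CCC1=C[C@H](c2ccc(OC)c(OC)c2)[C@@H]([C@@H](O[Si](C)(C)C(C)(C)C)C(C)=O)C1=O | intermediate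
13 | lithium (3S,4S,5S)-5-[(1R)-1-(tert-butyldimethylsilyloxy)-2-oxopropyl]-4-(3,4-dimethoxyphenyl)-3-methyl-2-(prop-2-en-1-yl)cyclopent-1-en-1-olate | C=CCC1=C(O[Li])[C@H]([C@@H](O[Si](C)(C)C(C)(C)C)C(C)=O)[C@@H](c2ccc(OC)c(OC)c2)[C@@H]1C | intermediate
14 | (1R)-1-(tert-butyldimethylsilyloxy)-1-[(1S,4S,5S)-5-(3,4-dimethoxyphenyl)-4-methyl-3-(prop-2-en-1-yl)-2-(triethylsilyloxy)cyclopent-2-en-1-yl]propan-2-one | C=CCC1=C(O[Si](CC)(CC)CC)[C@H]([C@@H](O[Si](C)(C)C(C)(C)C)C(C)=O)[C@@H](c2ccc(OC)c(OC)c2)[C@@H]1C | intermediate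
15 | (5R)-5-(tert-butyldimethylsilyloxy)-5-[(1S,4S,5S)-5-(3,4-dimethoxyphenyl)-4-methyl-3-(prop-2-en-1-yl)-2-(triethylsilyloxy)cyclopent-2-en-1-yl]-1,1,1-trifluoropentane-2,4-dione | C=CCC1=C(O[Si](CC)(CC)CC)[C@H]([C@@H](O[Si](C)(C)C(C)(C)C)C(=O)CC(=O)C(F)(F)F)[C@@H](c2ccc(OC)c(OC)c2)[C@@H]1C | intermediate
16 | (1R)-1-(tert-butyldimethylsilyloxy)-3-diazo-1-[(1S,4S,5S)-5-(3,4-dimethoxyphenyl)-4-methyl-3-(prop-2-en-1-yl)-2-(triethylsilyloxy)cyclopent-2-en-1-yl]propan-2-one | C=CCC1=C(O[Si](CC)(CC)CC)[C@H]([C@@H](O[Si](C)(C)C(C)(C)C)C(=O)C=[N+]=[N-])[C@@H](c2ccc(OC)c(OC)c2)[C@@H]1C | intermediate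
17 | (1S,2R,4S,5R,6S,7S,8R)-2-(tert-butyldimethylsilyloxy)-7-(3,4-dimethoxyphenyl)-6-methyl-5-(prop-2-en-1-yl)-8-(triethylsilyloxy)-4,8-cyclobicyclo[3.2.1]octan-3-one | C=CC[C@]12[C@H](C(=O)[C@H](O[Si](C)(C)C(C)(C)C)[C@@H]3[C@@H](c4ccc(OC)c(OC)c4)[C@@H]1C)[C@@]23O[Si](CC)(CC)CC | intermediate
18 | tris(dimethylamino)sulfonium (1S,2R,5R,6S,7S)-2-(tert-butyldimethylsilyloxy)-7-(3,4-dimethoxyphenyl)-6-methyl-8-oxo-5-(prop-2-en-1-yl)bicyclo[3.2.1]oct-3-en-3-olate | C=CC[C@@]12C=C([O-])[C@H](O[Si](C)(C)C(C)(C)C)[C@@H](C1=O)[C@@H](c1ccc(OC)c(OC)c1)[C@@H]2C.CN(C)[S+](N(C)C)N(C)C | intermediate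
19 | (1S,2R,5R,6S,7S)-2-(tert-butyldimethylsilyloxy)-7-(3,4-dimethoxyphenyl)-3-methoxy-6-methyl-5-(prop-2-en-1-yl)bicyclo[3.2.1]oct-3-en-8-one | C=CC[C@@]12C=C(OC)[C@H](O[Si](C)(C)C(C)(C)C)[C@@H](C1=O)[C@@H](c1ccc(OC)c(OC)c1)[C@@H]2C | intermediate
20 | (1S,2R,5R,6S,7S)-7-(3,4-dimethoxyphenyl)-2-hydroxy-3-methoxy-6-methyl-5-(prop-2-en-1-yl)bicyclo[3.2.1]oct-3-en-8-one | C=CC[C@@]12C=C(OC)[C@H](O)[C@@H](C1=O)[C@@H](c1ccc(OC)c(OC)c1)[C@@H]2C | target

**Totals**

Total step count: 12. Longest linear sequence: 12 steps (1 to 20).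

**Steps most likely to fail**

Step 11. The metal-free enolate may be protonated by adventitious water before it is alkylated, fluoride may begin to attack the C2 silyl ether, or methylation may drift from oxygen to C4. The fallback sets out from 17 and comes back at 19, and it separates ring opening from methylation. Buffered HF·pyridine (pyridine, THF, 0 °C) should remove the triethylsilyl group much faster than the secondary tert-butyldimethylsilyl group, and the freed 2-acylcyclopropanol opens by retro-aldol cleavage to the bicyclic 1,4-diketone (1S,2R,5S,6S,7S)-2-(tert-butyldimethylsilyloxy)-7-(3,4-dimethoxyphenyl)-6-methyl-5-(prop-2-en-1-yl)bicyclo[3.2.1]octane-3,8-dione F1. KN(SiMe3)2 (THF, −78 °C) should then deprotonate C4, since the C8 ketone lies between a bridgehead and a quaternary carbon and the C2 hydrogen is deactivated by its geminal silyloxy group. This gives the potassium C3 enolate F2 (not isolated), which is O-methylated with Me2SO4 in THF/DMPU to give 19.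

Step 10. The carbenoid may insert into the benzylic C7–H bond (also a 1,5 relationship and on the same ring face as the side chain) or attack the aryl ring, and the congested tetrasubstituted alkene may react so slowly that carbene dimerisation takes over. The fallback sets out from 14 and comes back at 19, and it makes the C4–C5 bond without a carbene by oxidative coupling of two silyl enol ethers. LiN(SiMe3)2 and Me3SiCl (THF, −78 °C) convert 14 into the bis(silyl enol ether) F3, in which the methyl ketone has become the CH2=C(OSiMe3) enol ether. (NH4)2Ce(NO3)6 with NaHCO3 in MeCN at −10 °C should oxidise the more electron-rich ring enol ether to a C5 radical that adds to the terminal carbon C4 of the second enol ether, again only on the face bearing the C1 side chain. A second oxidation and loss of both silyl groups then give the 1,4-diketone F1, which continues through enolate F2 to 19 as described for step 11.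

Step 3. The slim, achiral enal may discriminate poorly between anti and syn transition states or between the two enolate faces, and the 5-substituted cyclopentadiene character of enolate 6 narrows the usable temperature window. The fallback sets out from 4 and comes back at 9, and it uses a chiral aldehyde whose own bias reinforces both preferences. Ethyl (S)-lactate is silylated (Et3SiCl, imidazole, DMF) to ethyl (S)-2-(triethylsilyloxy)propanoate F4 and reduced (i-Bu2AlH, CH2Cl2, −78 °C) to (S)-2-(triethylsilyloxy)propanal F5. Its addition to boron enolate 6 under the conditions of step 3 should give the 2,3-anti-3,4-anti adduct (Felkin–Anh addition to the alpha-silyloxy aldehyde, matched with the anti and trans-to-aryl preferences), (4S,5S)-4-(3,4-dimethoxyphenyl)-5-[(1R,2S)-1-hydroxy-2-(triethylsilyloxy)propyl]cyclopent-2-en-1-one F6. TBSOTf and 2,6-lutidine give the bis(silyl ether) (4S,5S)-5-[(1R,2S)-1-(tert-butyldimethylsilyloxy)-2-(triethylsilyloxy)propyl]-4-(3,4-dimethoxyphenyl)cyclopent-2-en-1-one F7. PPTS in MeOH at 0 °C should remove only the triethylsilyl group to give the secondary alcohol (4S,5S)-5-[(1R,2S)-1-(tert-butyldimethylsilyloxy)-2-hydroxypropyl]-4-(3,4-dimethoxyphenyl)cyclopent-2-en-1-one F8, and Dess–Martin oxidation gives methyl ketone 9, which also bypasses the ozonolysis.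

**Further compounds**

F1 | step 11 | (1S,2R,5S,6S,7S)-2-(tert-butyldimethylsilyloxy)-7-(3,4-dimethoxyphenyl)-6-methyl-5-(prop-2-en-1-yl)bicyclo[3.2.1]octane-3,8-dione | C=CC[C@@]12CC(=O)[C@H](O[Si](C)(C)C(C)(C)C)[C@@H](C1=O)[C@@H](c1ccc(OC)c(OC)c1)[C@@H]2C
F2 | step 11 | potassium (1S,2R,5R,6S,7S)-2-(tert-butyldimethylsilyloxy)-7-(3,4-dimethoxyphenyl)-6-methyl-8-oxo-5-(prop-2-en-1-yl)bicyclo[3.2.1]oct-3-en-3-olate (not isolated) | C=CC[C@@]12C=C([O-])[C@H](O[Si](C)(C)C(C)(C)C)[C@@H](C1=O)[C@@H](c1ccc(OC)c(OC)c1)[C@@H]2C.[K+]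
F3 | step 10 | bis(silyl enol ether): 14 with its methyl ketone as the 2-(trimethylsilyloxy)prop-2-enyl enol ether, (1R) at C2 and (1S,4S,5S) in the ring | C=CCC1=C(O[Si](CC)(CC)CC)[C@H]([C@@H](O[Si](C)(C)C(C)(C)C)C(=C)O[Si](C)(C)C)[C@@H](c2ccc(OC)c(OC)c2)[C@@H]1C
F4 | step 3 | ethyl (S)-2-(triethylsilyloxy)propanoate | CCOC(=O)[C@H](C)O[Si](CC)(CC)CC
F5 | step 3 | (S)-2-(triethylsilyloxy)propanal | O=C[C@H](C)O[Si](CC)(CC)CC
F6 | step 3 | (4S,5S)-4-(3,4-dimethoxyphenyl)-5-[(1R,2S)-1-hydroxy-2-(triethylsilyloxy)propyl]cyclopent-2-en-1-one | C1=C[C@H](c2ccc(OC)c(OC)c2)[C@@H]([C@@H](O)[C@H](C)O[Si](CC)(CC)CC)C1=O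
F7 | step 3 | (4S,5S)-5-[(1R,2S)-1-(tert-butyldimethylsilyloxy)-2-(triethylsilyloxy)propyl]-4-(3,4-dimethoxyphenyl)cyclopent-2-en-1-one | C1=C[C@H](c2ccc(OC)c(OC)c2)[C@@H]([C@@H](O[Si](C)(C)C(C)(C)C)[C@H](C)O[Si](CC)(CC)CC)C1=O
F8 | step 3 | (4S,5S)-5-[(1R,2S)-1-(tert-butyldimethylsilyloxy)-2-hydroxypropyl]-4-(3,4-dimethoxyphenyl)cyclopent-2-en-1-one | C1=C[C@H](c2ccc(OC)c(OC)c2)[C@@H]([C@@H](O[Si](C)(C)C(C)(C)C)[C@H](C)O)C1=O
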